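The unit here is the substrate charged: in it the flask's reagent stands at 1.20, the reagent budget, against 2.40 in the ash run.

common to all: substrate 0.010 M

|  | reagent in the second phase | remark | time | volume of the second phase over the first |
|---|---|---|---|---|
| ash | 0.024 M | run made earlier |  |  |
| flask | 0.0120 M |  | 15 d | 1.0 |

ash run (percent of the substrate charged): time / h: target / % = 8.00: 10.9; 15.0: 6.7; 20.0: 3.5; 30.0: 2.3; 40.0: 1.3

(readings scatter by 0.5 percentage points)

* the best time, 15 d at the latest, for target
* the amount of target, in percent of the substrate charged, at that time
* the first time at which target reaches 9.9 %, in the same percent, in d

- in the second phase: reagent in the second phase; everything else is in the first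
- charges count per volume of the first phase; a concentration in a rate is the amount of a species over the volume of its own phase; every rate counts per litre of the first phase
- the earlier runs hold the two phases in the same ratio of volumes as the flask asked about

Target in the ash run falls from 10.9 % at 8.00 h to 1.3 % at 40.0 h, so target is itself consumed. Taking one reagent for each step, as the forecast does, the budget spent equals the target fraction plus twice the fraction that has gone past target. Since substrate, target and that further fraction sum to one, the substrate fraction left once the reagent is spent is one minus half the budget minus half the target still standing. The flask's budget lies below the two that a double step needs, which makes reagent the limiting reagent, so this reply commits to a flask that stops with a substrate fraction of at most 40.0 %. That balance bears on the end of the flask, not on its times.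

The forecast gives 15.7 % at 0.24 d and the asked level at 0.056 d, and says, with R the reagent and T the target: “With 1.2 equivalents, R lasts until T settles near 11%”.

The flask gives 14.1 % at 0.354 d and reaches the level at 0.127 d, both times later than forecast.

    reagent in the reaction phase + target → over-reaction product (k = 0.0110 /M/s)
    substrate + reagent in the reaction phase → target (k = 0.0150 /M/s)
    reagent in the reaction phase ⇌ reagent in the second phase, rate k3*([reagent in the reaction phase] - [reagent in the second phase]/K3) per volume of the first phase (partition coefficient = 2.40, kL = 7.80 × 10⁻⁵ /s)
    reagent in the reaction phase + target → over-reacted product (k = 0.0590 /M/s)

By 0.354 d the flask had turned substrate into target and part of that target further, with substrate at 65.7 %, target at 14.1 % and reagent in the second phase still at 48.4 % of its own charge. Target kept going to over-reacted product and over-reaction product as reagent in the second phase fell to 6.26 % at 1.50 d and 0 % at 7.50 d; target at 15.0 d stands at 9.41 %, which in the balance gives 35.3 % substrate left, and the flask holds 35 %. The neighbour charged with 0.040 M of substrate has a budget of 0.300 and ends with target at 12.5 %, so the balance gives 78.8 %, and that neighbour holds 79 %.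

The numbers in the tables are calculated for substances that don't exist.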